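**Plan**
1. Retrosynthesis: the chalcone Cα=Cβ bond (aldol condensation with the ring B aldehyde) and the ring A–acetyl bond (iodination, Stille coupling) are cut first, leaving a C3 boronate as the masked carbinol.
2. Enabling feature: the C3 carbinol sits between C2 (ethylene link to ring D) and C4, the CH2 allylic to the E-C5=C6 alkene that leads to the C7 diarylmethine. C3–C4 therefore maps onto a vinylboron unit, and C2–C3 and C4–C5 are cut together into ring D ethylboronate 18, vinyllithium 20 and the C7-bearing E-alkenyl bromide 14.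
3. Bromide 14 is cut at C5=C6 (cross-metathesis with vinyl pinacol boronate, then boron → iodine → bromine exchange) and at the C7–ring A bond (anti-SN2′ arylation of a ring C allylic picolinate by a ring A arylcopper reagent).
4. Forward order: C7–ring A bond, C5 homologation, three-component union of C1–C2, C3–C4 and C5–C7, ring A acetylation, C–B oxidation, chalcone condensation, removal of five methoxymethyl groups. The chain is only joined; no ring is formed at any stage.
5. Stereochemistry: C7 (R) by 1,3-chirality transfer from a carbinol set by Corey–Bakshi–Shibata reduction; C3 (S) by the chiral palladium catalyst and retentive C–B oxidation; both E-alkenes by E-selective bond formation with geometry-retentive halogen exchange.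

Key step: step 12

Remark: the heptene chain is numbered C1 (CH2 on ring D) to C7 (diarylmethine), ring A is the phloroglucinol-derived ring, ring B the chalcone aryl, ring C the aryl on C7 and ring D the aryl on C1. With this numbering the target is (3S,5E,7R); in substituent names counted from the attachment carbon, C7 is position 1 and C3 is position 5. MOMCl is chloromethyl methyl ether, NIS is N-iodosuccinimide.

**Step 1**
Reactants: 1 5-methoxybenzene-1,3-diol
Product: 2 1-methoxy-3,5-bis(methoxymethoxy)benzene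
Conditions: NaH (2.4 equiv), MOMCl (2.4 equiv), DMF, 0 °C → rt
Reagents that add atoms: chloromethyl methyl ether, COCCl
Why: Williamson O-alkylation of the bis-phenoxide gives the bis-acetal whose two acetal oxygens later direct lithiation to the carbon between them.

**Step 2**
Reactants: 3 (3E)-4-(4-hydroxyphenyl)but-3-en-2-one
Product: 4 (3E)-4-[4-(methoxymethoxy)phenyl]but-3-en-2-one
Conditions: NaH (1.05 equiv), MOMCl (1.1 equiv), THF/DMF, 0 °C
Reagents that add atoms: chloromethyl methyl ether, COCCl
Why: The phenol is far more acidic than the methyl ketone, so one equivalent of base gives the phenoxide and Williamson O-alkylation follows.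

**Step 3**
Reactants: 4 (3E)-4-[4-(methoxymethoxy)phenyl]but-3-en-2-one
Product: 5 (2S,3E)-4-[4-(methoxymethoxy)phenyl]but-3-en-2-ol
Conditions: (R)-1-methyl-3,3-diphenyltetrahydro-1H,3H-pyrrolo[1,2-c][1,3,2]oxazaborole [(R)-Me-CBS, 15 mol%], catecholborane (1.8 equiv), toluene, −78 °C; aq. NaOH work-up
Reagents that add atoms: none
Why: Corey–Bakshi–Shibata reduction, in which the ketone binds the oxazaborolidine with the alkenyl group as the large substituent, so the (R)-catalyst should deliver hydride to the face that gives the (S)-carbinol; catecholborane at low temperature avoids hydroboration of the alkene.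

**Step 4**
Reactants: 5 (2S,3E)-4-[4-(methoxymethoxy)phenyl]but-3-en-2-ol
Product: 6 (2S,3E)-4-[4-(methoxymethoxy)phenyl]but-3-en-2-yl pyridine-2-carboxylate
Conditions: pyridine-2-carboxylic acid, DCC, 4-(dimethylamino)pyridine (cat.), CH2Cl2, 0 °C → rt
Reagents that add atoms: pyridine-2-carboxylic acid, OC(=O)c1ccccn1
Why: Steglich esterification acylates oxygen without touching the carbinol configuration and installs the chelating picolinoxy leaving group.

**Step 5**
Reactants: 2 1-methoxy-3,5-bis(methoxymethoxy)benzene; 6 (2S,3E)-4-[4-(methoxymethoxy)phenyl]but-3-en-2-yl pyridine-2-carboxylate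
Product: 10 5-methoxy-1,3-bis(methoxymethoxy)-2-[(1R,2E)-1-[4-(methoxymethoxy)phenyl]but-2-en-1-yl]benzene, via aryllithium 7 (not isolated), via arylmagnesium bromide 8 (not isolated), via diarylcuprate 9 (not isolated)
Conditions: 2 (2.2 equiv), n-BuLi (2.1 equiv), THF, 0 °C; MgBr2·OEt2 (2.2 equiv); CuBr·SMe2 (1.05 equiv), −20 °C; then 6, −20 → 0 °C; aq. NH4Cl
Reagents that add atoms: none
Why: Directed ortho-metalation between the two cooperating methoxymethoxy groups, transmetalation to magnesium and copper, then anti-SN2′ allylic substitution in which magnesium bound to the picolinoxy group activates it and copper attacks the aryl-bearing γ-carbon on the face opposite the leaving group, in the conformer with the carbinol hydrogen in the alkene plane, so the (S)-carbinol is relayed to (R)-C7 with an E-propenyl group.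

**Step 6**
Reactants: 10 5-methoxy-1,3-bis(methoxymethoxy)-2-[(1R,2E)-1-[4-(methoxymethoxy)phenyl]but-2-en-1-yl]benzene; 11 2-ethenyl-4,4,5,5-tetramethyl-1,3,2-dioxaborolane
Product: 12 2-[(1E,3R)-3-[4-methoxy-2,6-bis(methoxymethoxy)phenyl]-3-[4-(methoxymethoxy)phenyl]prop-1-en-1-yl]-4,4,5,5-tetramethyl-1,3,2-dioxaborolane
Conditions: 11 (3 equiv), second-generation Hoveyda–Grubbs catalyst RuCl2(H2IMes)(=CH-C6H4-2-O-i-Pr) (5 mol%), 1,4-benzoquinone (10 mol%), CH2Cl2, 40 °C
Reagents that add atoms: none
Why: Olefin cross-metathesis exchanges the ethylidene terminus for a borylmethylidene unit with loss of volatile propene, the bulky boronate favours the E-alkene, and the quinone suppresses ruthenium hydride migration of the alkene toward C7.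

**Step 7**
Reactants: 12 the (1E,3R)-alkenyl pinacol boronate
Product: 13 2-[(1R,2E)-3-iodo-1-[4-(methoxymethoxy)phenyl]prop-2-en-1-yl]-5-methoxy-1,3-bis(methoxymethoxy)benzene
Conditions: 3 M aq. NaOH (3 equiv), THF, 0 °C; I2 (1.2 equiv), 0 °C; aq. Na2S2O3
Reagents that add atoms: iodine, II
Why: Iododeboronation of the hydroxide-activated alkenylboronate by ipso attack of iodine retains the alkene geometry, and the anionic boronate should react with iodine much faster than the trialkoxy ring A does without an oxidant or acid.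

**Step 8**
Reactants: 13 the (1R,2E)-alkenyl iodide
Product: 14 2-[(1R,2E)-3-bromo-1-[4-(methoxymethoxy)phenyl]prop-2-en-1-yl]-5-methoxy-1,3-bis(methoxymethoxy)benzene
Conditions: CuI (10 mol%), trans-N,N′-dimethylcyclohexane-1,2-diamine (20 mol%), Me4NBr (3 equiv), EtOH, 100 °C, sealed tube
Reagents that add atoms: tetramethylammonium bromide, C[N+](C)(C)C.[Br-]
Why: Copper-catalysed vinylic Finkelstein reaction (halogen exchange at the alkenyl carbon on monovalent copper with a diamine ligand) keeps the E geometry and is driven by excess bromide, giving the halide for which triflate-salt scavenging in the next coupling is established.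

**Step 9**
Reactants: 15 4-hydroxybenzaldehyde
Product: 16 4-(methoxymethoxy)benzaldehyde
Conditions: NaH (1.1 equiv), MOMCl (1.2 equiv), DMF, 0 °C → rt
Reagents that add atoms: chloromethyl methyl ether, COCCl
Why: Williamson O-alkylation of the phenoxide; the product serves both as the ring D precursor and as the ring B aldehyde.

**Step 10**
Reactants: 16 4-(methoxymethoxy)benzaldehyde
Product: 17 1-ethenyl-4-(methoxymethoxy)benzene
Conditions: Ph3PCH3Br, KOt-Bu, THF, 0 °C → rt
Reagents that add atoms: methyltriphenylphosphonium bromide, C[P+](c1ccccc1)(c1ccccc1)c1ccccc1.[Br-]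
Why: Wittig methylenation with the non-stabilised ylide converts the aldehyde into the styrene and leaves the acetal untouched.

**Step 11**
Reactants: 17 1-ethenyl-4-(methoxymethoxy)benzene
Product: 18 2-[2-[4-(methoxymethoxy)phenyl]ethyl]-4,4,5,5-tetramethyl-1,3,2-dioxaborolane
Conditions: pinacolborane (1.2 equiv), [Ir(cod)Cl]2 (1.5 mol%), 1,2-bis(diphenylphosphino)ethane (3 mol%), CH2Cl2, rt
Reagents that add atoms: pinacolborane, [H]B1OC(C)(C)C(C)(C)O1
Why: Iridium-catalysed hydroboration of a vinylarene places boron on the terminal carbon (anti-Markovnikov) and gives the primary alkylboronate.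

**Step 12**
Reactants: 18 2-[2-[4-(methoxymethoxy)phenyl]ethyl]-4,4,5,5-tetramethyl-1,3,2-dioxaborolane; 19 tetraethenylstannane; 14 the (1R,2E)-alkenyl bromide
Product: 22 2-[(3S,5E,7R)-7-[4-methoxy-2,6-bis(methoxymethoxy)phenyl]-1,7-bis[4-(methoxymethoxy)phenyl]hept-5-en-3-yl]-4,4,5,5-tetramethyl-1,3,2-dioxaborolane, via vinyllithium 20 (not isolated), via lithium vinylborate complex 21 (not isolated)
Conditions: 19 (0.3 equiv), n-BuLi (1.2 equiv), pentane then Et2O; 18 (1.2 equiv), THF, 0 °C → rt; then 14 (1.0 equiv), Pd(OAc)2 (2 mol%), 1,1′-bis[bis(4-methoxy-3,5-dimethylphenyl)phosphino]-2,2′-bis[α-(dimethylamino)benzyl]ferrocene (MandyPhos type, enantiomer that gives 3S, 2.4 mol%), KOSO2CF3 (2 equiv), THF, 60 °C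
Reagents that add atoms: none
Why: Oxidative addition of 14 to zerovalent palladium and removal of bromide by the triflate salt give a cationic divalent alkenylpalladium species that binds the vinyl group of borate 21; this triggers 1,2-migration of the 2-arylethyl group from boron to C3 anti to palladium as the metal bonds C4, and reductive elimination then forms C4–C5. The closest known reaction type is the palladium-catalysed enantioselective conjunctive cross-coupling of vinylboron ate complexes with C(sp2) halides or triflates. No ring is closed. The C3 stereocentre is set by the chiral ferrocenyl bisphosphine, which selects the alkene face that palladium binds, and the remote C7 centre should have no influence. The step needs reaction at the alkenyl C–Br bond with retention of the E geometry and migration in preference to direct vinyl transfer; the unhindered E-bromide, the primary alkyl migrating group and the wide-bite-angle ligand secure this.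

**Step 13**
Reactants: 22 the (3S,5E,7R)-C3 pinacol boronate
Product: 23 2-[(3S,5E,7R)-7-[3-iodo-4-methoxy-2,6-bis(methoxymethoxy)phenyl]-1,7-bis[4-(methoxymethoxy)phenyl]hept-5-en-3-yl]-4,4,5,5-tetramethyl-1,3,2-dioxaborolane
Conditions: NIS (1.0 equiv), MeCN, 0 °C, dark
Reagents that add atoms: N-iodosuccinimide, O=C1CCC(=O)N1I
Why: Electrophilic aromatic iodination picks ring A, whose three alkoxy groups make it far more nucleophilic than rings C and D or the alkene; its two open positions are equivalent by rotation about the C7–aryl bond, the first iodine deactivates the ring, and with boron still on C3 there is no hydroxyl to start an iodoetherification of the C5=C6 alkene.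

**Step 14**
Reactants: 23 the ring A iodide
Product: 25 1-[6-methoxy-2,4-bis(methoxymethoxy)-3-[(1R,2E,5S)-1,7-bis[4-(methoxymethoxy)phenyl]-5-(4,4,5,5-tetramethyl-1,3,2-dioxaborolan-2-yl)hept-2-en-1-yl]phenyl]ethan-1-one, via enol ether 24 (not isolated)
Conditions: tributyl(1-ethoxyethenyl)stannane (1.5 equiv), Pd(PPh3)4 (10 mol%), toluene, 100 °C; then 0.5 M HCl, THF, 0 °C, brief
Reagents that add atoms: tributyl(1-ethoxyethenyl)stannane, CCCC[Sn](CCCC)(CCCC)C(=C)OCC; water, O
Why: Stille coupling of the aryl iodide under neutral conditions (a secondary alkylboronate does not transmetalate without base) gives an enol ether that dilute acid hydrolyses to the methyl ketone much faster than it cleaves aryl methoxymethyl ethers.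

**Step 15**
Reactants: 25 the ring A methyl ketone with C3 boronate
Product: 26 1-[3-[(1R,2E,5S)-5-hydroxy-1,7-bis[4-(methoxymethoxy)phenyl]hept-2-en-1-yl]-6-methoxy-2,4-bis(methoxymethoxy)phenyl]ethan-1-one
Conditions: 30% H2O2, 3 M aq. NaOH, THF, 0 °C
Reagents that add atoms: hydrogen peroxide, OO
Why: Oxidation of the C–B bond by hydroperoxide goes by 1,2-shift of carbon from boron to oxygen with retention, so the catalyst-set configuration becomes the (S)-carbinol; the non-phenolic aryl ketone is inert to cold alkaline peroxide.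

**Step 16**
Reactants: 26 the ring A methyl ketone with free C3 hydroxyl; 16 4-(methoxymethoxy)benzaldehyde
Product: 27 (2E)-1-[3-[(1R,2E,5S)-5-hydroxy-1,7-bis[4-(methoxymethoxy)phenyl]hept-2-en-1-yl]-6-methoxy-2,4-bis(methoxymethoxy)phenyl]-3-[4-(methoxymethoxy)phenyl]prop-2-en-1-one
Conditions: 16 (1.5 equiv), KOH (excess), EtOH, rt
Reagents that add atoms: none
Why: Claisen–Schmidt condensation of the methyl ketone enolate with the non-enolisable aldehyde and loss of water gives the E-enone, as is usual for 2′,6′-dialkoxyacetophenones; the C3 hydroxyl and the C7–H are not affected by alcoholic KOH at room temperature.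

**Step 17**
Reactants: 27 the penta(methoxymethyl)-protected chalcone
Product: 28 epicalyxin B [(2E)-1-[2,4-dihydroxy-3-[(1R,2E,5S)-5-hydroxy-1,7-bis(4-hydroxyphenyl)hept-2-en-1-yl]-6-methoxyphenyl]-3-(4-hydroxyphenyl)prop-2-en-1-one]
Conditions: conc. HCl (few equiv), MeOH, rt → 40 °C
Reagents that add atoms: none
Why: Acid-catalysed acetal exchange with methanol removes all five aryl methoxymethyl groups, the standard last step for polyhydroxychalcones, under conditions mild enough for the enone, the homoallylic alcohol and the C7 centre.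

**Compound list**
1 | 5-methoxybenzene-1,3-diol (5-methoxyresorcinol) | COc1cc(O)cc(O)c1 | starting material
2 | 1-methoxy-3,5-bis(methoxymethoxy)benzene | COCOc1cc(OC)cc(OCOC)c1 | intermediate
3 | (3E)-4-(4-hydroxyphenyl)but-3-en-2-one | CC(=O)/C=C/c1ccc(O)cc1 | starting material
4 | (3E)-4-[4-(methoxymethoxy)phenyl]but-3-en-2-one | CC(=O)/C=C/c1ccc(OCOC)cc1 | intermediate
5 | (2S,3E)-4-[4-(methoxymethoxy)phenyl]but-3-en-2-ol | C[C@H](O)/C=C/c1ccc(OCOC)cc1 | intermediate
6 | (2S,3E)-4-[4-(methoxymethoxy)phenyl]but-3-en-2-yl pyridine-2-carboxylate | C[C@H](OC(=O)c1ccccn1)/C=C/c1ccc(OCOC)cc1 | intermediate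
7 | [4-methoxy-2,6-bis(methoxymethoxy)phenyl]lithium | [Li]c1c(OCOC)cc(OC)cc1OCOC | intermediate
8 | [4-methoxy-2,6-bis(methoxymethoxy)phenyl]magnesium bromide | Br[Mg]c1c(OCOC)cc(OC)cc1OCOC | intermediate
9 | bromomagnesium bis[4-methoxy-2,6-bis(methoxymethoxy)phenyl]cuprate | COCOc1cc(OC)cc(OCOC)c1[Cu-]c1c(OCOC)cc(OC)cc1OCOC.[Mg+]Br | intermediate
10 | 5-methoxy-1,3-bis(methoxymethoxy)-2-[(1R,2E)-1-[4-(methoxymethoxy)phenyl]but-2-en-1-yl]benzene | COc1cc(OCOC)c([C@H](/C=C/C)c2ccc(OCOC)cc2)c(OCOC)c1 | intermediate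
11 | 2-ethenyl-4,4,5,5-tetramethyl-1,3,2-dioxaborolane (vinylboronic acid pinacol ester) | C=CB1OC(C)(C)C(C)(C)O1 | starting material
12 | 2-[(1E,3R)-3-[4-methoxy-2,6-bis(methoxymethoxy)phenyl]-3-[4-(methoxymethoxy)phenyl]prop-1-en-1-yl]-4,4,5,5-tetramethyl-1,3,2-dioxaborolane | COc1cc(OCOC)c([C@H](/C=C/B2OC(C)(C)C(C)(C)O2)c2ccc(OCOC)cc2)c(OCOC)c1 | intermediate
13 | 2-[(1R,2E)-3-iodo-1-[4-(methoxymethoxy)phenyl]prop-2-en-1-yl]-5-methoxy-1,3-bis(methoxymethoxy)benzene | COc1cc(OCOC)c([C@H](/C=C/I)c2ccc(OCOC)cc2)c(OCOC)c1 | intermediate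
14 | 2-[(1R,2E)-3-bromo-1-[4-(methoxymethoxy)phenyl]prop-2-en-1-yl]-5-methoxy-1,3-bis(methoxymethoxy)benzene | COc1cc(OCOC)c([C@H](/C=C/Br)c2ccc(OCOC)cc2)c(OCOC)c1 | intermediate
15 | 4-hydroxybenzaldehyde | O=Cc1ccc(O)cc1 | starting material
16 | 4-(methoxymethoxy)benzaldehyde | COCOc1ccc(C=O)cc1 | intermediate
17 | 1-ethenyl-4-(methoxymethoxy)benzene | C=Cc1ccc(OCOC)cc1 | intermediate
18 | 2-[2-[4-(methoxymethoxy)phenyl]ethyl]-4,4,5,5-tetramethyl-1,3,2-dioxaborolane | CC1(C)OB(CCc2ccc(OCOC)cc2)OC1(C)C | intermediate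
19 | tetraethenylstannane (tetravinyltin) | C=C[Sn](C=C)(C=C)C=C | starting material
20 | vinyllithium | [Li]C=C | intermediate
21 | lithium ethenyl[2-[4-(methoxymethoxy)phenyl]ethyl](pinacolato)borate | [Li+].C=C[B-]1(CCc2ccc(OCOC)cc2)OC(C)(C)C(C)(C)O1 | intermediate
22 | 2-[(3S,5E,7R)-7-[4-methoxy-2,6-bis(methoxymethoxy)phenyl]-1,7-bis[4-(methoxymethoxy)phenyl]hept-5-en-3-yl]-4,4,5,5-tetramethyl-1,3,2-dioxaborolane | COc1cc(OCOC)c([C@H](/C=C/C[C@@H](B2OC(C)(C)C(C)(C)O2)CCc2ccc(OCOC)cc2)c2ccc(OCOC)cc2)c(OCOC)c1 | intermediate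
23 | 2-[(3S,5E,7R)-7-[3-iodo-4-methoxy-2,6-bis(methoxymethoxy)phenyl]-1,7-bis[4-(methoxymethoxy)phenyl]hept-5-en-3-yl]-4,4,5,5-tetramethyl-1,3,2-dioxaborolane | COc1cc(OCOC)c([C@H](/C=C/C[C@@H](B2OC(C)(C)C(C)(C)O2)CCc2ccc(OCOC)cc2)c2ccc(OCOC)cc2)c(OCOC)c1I | intermediate
24 | 2-[(3S,5E,7R)-7-[3-(1-ethoxyethenyl)-4-methoxy-2,6-bis(methoxymethoxy)phenyl]-1,7-bis[4-(methoxymethoxy)phenyl]hept-5-en-3-yl]-4,4,5,5-tetramethyl-1,3,2-dioxaborolane | COc1cc(OCOC)c([C@H](/C=C/C[C@@H](B2OC(C)(C)C(C)(C)O2)CCc2ccc(OCOC)cc2)c2ccc(OCOC)cc2)c(OCOC)c1C(=C)OCC | intermediate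
25 | 1-[6-methoxy-2,4-bis(methoxymethoxy)-3-[(1R,2E,5S)-1,7-bis[4-(methoxymethoxy)phenyl]-5-(4,4,5,5-tetramethyl-1,3,2-dioxaborolan-2-yl)hept-2-en-1-yl]phenyl]ethan-1-one | COc1cc(OCOC)c([C@H](/C=C/C[C@@H](B2OC(C)(C)C(C)(C)O2)CCc2ccc(OCOC)cc2)c2ccc(OCOC)cc2)c(OCOC)c1C(C)=O | intermediate
26 | 1-[3-[(1R,2E,5S)-5-hydroxy-1,7-bis[4-(methoxymethoxy)phenyl]hept-2-en-1-yl]-6-methoxy-2,4-bis(methoxymethoxy)phenyl]ethan-1-one | COc1cc(OCOC)c([C@H](/C=C/C[C@@H](O)CCc2ccc(OCOC)cc2)c2ccc(OCOC)cc2)c(OCOC)c1C(C)=O | intermediate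
27 | (2E)-1-[3-[(1R,2E,5S)-5-hydroxy-1,7-bis[4-(methoxymethoxy)phenyl]hept-2-en-1-yl]-6-methoxy-2,4-bis(methoxymethoxy)phenyl]-3-[4-(methoxymethoxy)phenyl]prop-2-en-1-one | COc1cc(OCOC)c([C@H](/C=C/C[C@@H](O)CCc2ccc(OCOC)cc2)c2ccc(OCOC)cc2)c(OCOC)c1C(=O)/C=C/c1ccc(OCOC)cc1 | intermediate
28 | epicalyxin B, (2E)-1-[2,4-dihydroxy-3-[(1R,2E,5S)-5-hydroxy-1,7-bis(4-hydroxyphenyl)hept-2-en-1-yl]-6-methoxyphenyl]-3-(4-hydroxyphenyl)prop-2-en-1-one | COc1cc(O)c([C@H](/C=C/C[C@@H](O)CCc2ccc(O)cc2)c2ccc(O)cc2)c(O)c1C(=O)/C=C/c1ccc(O)cc1 | target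

**Totals**
Total step count: 17. Longest linear sequence: 13 steps (3 → 4 → 5 → 6 → 10 → 12 → 13 → 14 → 22 → 23 → 25 → 26 → 27 → 28, steps 2–8 and 12–17).

**Steps most likely to fail**

Step 5. What may go wrong: lithiation may not stay at the carbon between the two methoxymethoxy groups, the doubly ortho-substituted aryl group may transfer from copper too slowly, or the electron-rich picolinate may ionise before C–C bond formation, so that attack is no longer purely anti and γ and the transfer of chirality is eroded. Fallback: C7 is set by catalyst control with the roles of the two rings exchanged. The sequence sets out from arene 2. Lithiation and quenching with DMF should give 4-methoxy-2,6-bis(methoxymethoxy)benzaldehyde F1, freed from any regioisomer by crystallisation. Horner–Wadsworth–Emmons olefination with triethyl phosphonoacetate and NaH gives ethyl (2E)-3-[4-methoxy-2,6-bis(methoxymethoxy)phenyl]prop-2-enoate F2. Reduction with i-Bu2AlH gives (2E)-3-[4-methoxy-2,6-bis(methoxymethoxy)phenyl]prop-2-en-1-ol F3, and diethyl chlorophosphate with pyridine gives diethyl (2E)-3-[4-methoxy-2,6-bis(methoxymethoxy)phenyl]prop-2-en-1-yl phosphate F4. In parallel, 4-bromophenol is converted with NaH and MOMCl into 1-bromo-4-(methoxymethoxy)benzene F5 and then with magnesium into [4-(methoxymethoxy)phenyl]magnesium bromide F6. Copper-catalysed enantioselective allylic arylation of F4 with F6 (CuCl, chiral N-heterocyclic carbene ligand, SN2′ attack at the aryl-bearing carbon) should give 5-methoxy-1,3-bis(methoxymethoxy)-2-[(1R)-1-[4-(methoxymethoxy)phenyl]prop-2-en-1-yl]benzene F7. Cross-metathesis of F7 with 11 under the conditions of step 6 comes back to the route at 12.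

Step 12. What may go wrong: bromide may inhibit the cationic palladium intermediate, the vinyl group may be transferred directly (Suzuki–Miyaura pathway) instead of undergoing the metallate shift, or face selection at C3 may be insufficient. Fallback: C3 is set on a two-carbon-shorter alkene and C4–C5 is formed by an ordinary cross-coupling. The sequence sets out from boronate 18 and bromide 14. Borate complex 21, made from 18 as in step 12, is treated with I2 and then NaOMe (Zweifel olefination) to give 1-(but-3-en-1-yl)-4-(methoxymethoxy)benzene F8. Platinum-catalysed enantioselective diboration with bis(pinacolato)diboron (Pt(dba)3, chiral TADDOL-derived phosphonite) should give 2,2′-[(2R)-4-[4-(methoxymethoxy)phenyl]butane-1,2-diyl]bis(4,4,5,5-tetramethyl-1,3,2-dioxaborolane) F9. Site-selective Suzuki–Miyaura coupling of the primary C–B bond of F9 with 14 (Pd(OAc)2, 2-dicyclohexylphosphino-2′,6′-diisopropoxybiphenyl, KOH, THF/H2O) comes back to the route at 22.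

Step 8. What may go wrong: the iodide–bromide exchange may stop at an equilibrium mixture that cannot be separated, or the alkene may isomerise at 100 °C. Fallback: the iodide is bypassed by ipso-bromination of a more nucleophilic boron species. The sequence sets out from alkenylboronate 12. KHF2 in MeOH/H2O gives potassium trifluoro[(1E,3R)-3-[4-methoxy-2,6-bis(methoxymethoxy)phenyl]-3-[4-(methoxymethoxy)phenyl]prop-1-en-1-yl]borate F10. One equivalent of N-bromosuccinimide in MeCN/H2O at low temperature (bromodeboronation with retention) comes back to the route at 14. Bromination of ring A competes in that reaction, which is why it is the fallback and not the main path.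

**Further compounds**
F1 | step 5 | 4-methoxy-2,6-bis(methoxymethoxy)benzaldehyde | COCOc1cc(OC)cc(OCOC)c1C=O
F2 | step 5 | ethyl (2E)-3-[4-methoxy-2,6-bis(methoxymethoxy)phenyl]prop-2-enoate | CCOC(=O)/C=C/c1c(OCOC)cc(OC)cc1OCOC
F3 | step 5 | (2E)-3-[4-methoxy-2,6-bis(methoxymethoxy)phenyl]prop-2-en-1-ol | OC/C=C/c1c(OCOC)cc(OC)cc1OCOC
F4 | step 5 | diethyl (2E)-3-[4-methoxy-2,6-bis(methoxymethoxy)phenyl]prop-2-en-1-yl phosphate | CCOP(=O)(OCC)OC/C=C/c1c(OCOC)cc(OC)cc1OCOC
F5 | step 5 | 1-bromo-4-(methoxymethoxy)benzene | COCOc1ccc(Br)cc1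
F6 | step 5 | [4-(methoxymethoxy)phenyl]magnesium bromide | COCOc1ccc([Mg]Br)cc1
F7 | step 5 | 5-methoxy-1,3-bis(methoxymethoxy)-2-[(1R)-1-[4-(methoxymethoxy)phenyl]prop-2-en-1-yl]benzene | COc1cc(OCOC)c([C@H](C=C)c2ccc(OCOC)cc2)c(OCOC)c1
F8 | step 12 | 1-(but-3-en-1-yl)-4-(methoxymethoxy)benzene | C=CCCc1ccc(OCOC)cc1
F9 | step 12 | 2,2′-[(2R)-4-[4-(methoxymethoxy)phenyl]butane-1,2-diyl]bis(4,4,5,5-tetramethyl-1,3,2-dioxaborolane) | CC1(C)OB(C[C@@H](B2OC(C)(C)C(C)(C)O2)CCc2ccc(OCOC)cc2)OC1(C)C
F10 | step 8 | potassium trifluoro[(1E,3R)-3-[4-methoxy-2,6-bis(methoxymethoxy)phenyl]-3-[4-(methoxymethoxy)phenyl]prop-1-en-1-yl]borate | COc1cc(OCOC)c([C@H](/C=C/[B-](F)(F)F)c2ccc(OCOC)cc2)c(OCOC)c1.[K+]
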